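**Retrosynthetic overview**
- The target is disconnected at the C5 acrylic acid (Heck reaction of an aryl bromide with acrylic acid) and at the C3 CH2OH (hydride reduction of a C3 methyl ester, which also removes a phenol pivalate).
- The trans-2-aryl-2,3-dihydrobenzofuran-3-carboxylate comes from an iodine(III) oxidative ring contraction (1,2-aryl shift) of a (2S)-flavanone. C2 is carried over and C3 is set trans during the shift.
- The (2S)-flavanone comes from a catalytic enantioselective oxa-Michael cyclisation of a 2'-hydroxychalcone (the new step).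
- The chalcone comes from an aldol condensation of 5'-bromo-2'-hydroxy-3'-methoxyacetophenone (from 4-bromophenol and acetyl chloride) with O-pivaloyl syringaldehyde (from p-cresol).
- Ring order: both benzene rings are bought; the pyranone ring is closed in step 8 and contracted to the dihydrofuran ring in step 9.

Assumption: the sense of induction of the step 8 catalyst cannot be predicted with confidence. It can be derived from D- or L-tert-leucine, and a test run settles which form gives the (2S)-flavanone.

**Step 1**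
Reactants: 1 4-bromophenol; 2 acetyl chloride
Product: 4 1-(5-bromo-2-hydroxyphenyl)ethan-1-one, via 4-bromophenyl acetate 3 (not isolated)
Conditions: AcCl (1.1 equiv), neat, 60 °C; then AlCl3 (1.6 equiv), 130 °C; ice/HCl
Reagents that add atoms: none
Why: O-acetylation followed by AlCl3 Fries rearrangement; the para position is blocked by Br, so the acetyl group can only go ortho to the OH.

**Step 2**
Reactants: 4 1-(5-bromo-2-hydroxyphenyl)ethan-1-one
Product: 5 1-(5-bromo-2-hydroxy-3-iodophenyl)ethan-1-one
Conditions: NIS (1.1 equiv), TFA (30 mol %), MeCN, rt→50 °C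
Reagents that add atoms: N-iodosuccinimide O=C1CCC(=O)N1I
Why: Electrophilic aromatic iodination; the only free position activated by the phenol (ortho to OH, para being brominated) is attacked.

**Step 3**
Reactants: 5 1-(5-bromo-2-hydroxy-3-iodophenyl)ethan-1-one
Product: 6 1-(5-bromo-2-hydroxy-3-methoxyphenyl)ethan-1-one
Conditions: NaOMe (4 equiv), CuI (10 mol %), 1,10-phenanthroline (20 mol %), MeOH–DMF, 70 °C; aq. HCl
Reagents that add atoms: sodium methoxide C[O-].[Na+]
Why: Ullmann-type Cu(I)-catalysed methoxylation of an o-halophenol; C–I reacts with copper much faster than C–Br, so at 70 °C only the iodide is exchanged and the bromide is kept for step 11.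

**Step 4**
Reactants: 7 4-methylphenol
Product: 10 3,5-dibromo-4-hydroxybenzaldehyde, via 2,6-dibromo-4-methylphenol 8 (not isolated), via 2,6-dibromo-4-(dibromomethyl)phenol 9 (not isolated)
Conditions: Br2 (2.05 equiv), o-dichlorobenzene, 35 °C; Br2 (2.05 equiv), 155 °C; H2O, 100 °C
Reagents that add atoms: bromine BrBr; water O
Why: Electrophilic ring bromination at both ortho positions, then high-temperature side-chain bromination to the benzal bromide and its hydrolysis, the established one-pot route from p-cresol to this aldehyde.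

**Step 5**
Reactants: 10 3,5-dibromo-4-hydroxybenzaldehyde
Product: 11 4-hydroxy-3,5-dimethoxybenzaldehyde (syringaldehyde)
Conditions: NaOMe (5 equiv), CuCl (25 mol %), DMF–MeOH, 115 °C; aq. HCl
Reagents that add atoms: sodium methoxide C[O-].[Na+]
Why: Cu-catalysed Ullmann methoxylation of both o-bromides, the classical syringaldehyde preparation.

**Step 6**
Reactants: 11 4-hydroxy-3,5-dimethoxybenzaldehyde
Product: 12 4-formyl-2,6-dimethoxyphenyl pivalate
Conditions: PivCl (1.3 equiv), Et3N (1.6 equiv), DMAP (10 mol %), CH2Cl2, rt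
Reagents that add atoms: pivaloyl chloride CC(C)(C)C(Cl)=O
Why: DMAP-catalysed O-acylation; the pivalate makes ring B electron-poor (no phenol oxidation, no B-ring migration and no C2–O ionisation in step 9) and is removed by the hydride in step 10.

**Step 7**
Reactants: 6 1-(5-bromo-2-hydroxy-3-methoxyphenyl)ethan-1-one; 12 4-formyl-2,6-dimethoxyphenyl pivalate
Product: 13 (2E)-1-(5-bromo-2-hydroxy-3-methoxyphenyl)-3-[3,5-dimethoxy-4-(pivaloyloxy)phenyl]prop-2-en-1-one
Conditions: BF3·OEt2 (2 equiv), 1,4-dioxane, rt; aq. NaHCO3/MeOH work-up; recrystallise free of any flavanone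
Reagents that add atoms: none
Why: BF3-mediated Claisen–Schmidt aldol condensation under acidic conditions that spare the aryl ester, giving the thermodynamic E-enone.

**Step 8**
Reactants: 13 (2E)-1-(5-bromo-2-hydroxy-3-methoxyphenyl)-3-[3,5-dimethoxy-4-(pivaloyloxy)phenyl]prop-2-en-1-one
Product: 14 4-[(2S)-6-bromo-8-methoxy-4-oxochroman-2-yl]-2,6-dimethoxyphenyl pivalate
Conditions: bifunctional iminophosphorane catalyst 1-[3,5-bis(trifluoromethyl)phenyl]-3-[3,3-dimethyl-1-{[tris(4-methoxyphenyl)-λ5-phosphanylidene]amino}butan-2-yl]thiourea (10 mol %, the enantiomer that gives the (2S)-flavanone), toluene, −20→0 °C; AcOH quench at full conversion; recrystallise (EtOH)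
Reagents that add atoms: none
Why: Proposed new method: enantioselective 6-endo-trig oxa-Michael cyclisation of a non-activated 2'-hydroxychalcone under superbase/thiourea catalysis; the iminophosphorane fully deprotonates the chelated phenol and so breaks the O–H···O=C hydrogen bond that holds the oxygen away from Cβ, the thiourea binds the enone carbonyl and then the enolate, the chiral ion pair delivers the aryloxide to one face of Cβ to set C2 as (S), and proton return from P–N–H+ frees the catalyst under kinetic control; the closest known reactions are amine–thiourea-catalysed oxa-Michael cyclisations of α-ester-activated 2'-hydroxychalcones and iminophosphorane-catalysed oxa-Michael additions of alcohols to enoates.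

**Step 9**
Reactants: 14 4-[(2S)-6-bromo-8-methoxy-4-oxochroman-2-yl]-2,6-dimethoxyphenyl pivalate
Product: 17 methyl (2S,3S)-5-bromo-2-[3,5-dimethoxy-4-(pivaloyloxy)phenyl]-7-methoxy-2,3-dihydro-1-benzofuran-3-carboxylate, via flavanone dimethyl ketal 15 (not isolated), via 4-methoxy-2H-chromene enol ether 16 (not isolated)
Conditions: PhI(OAc)2 (1.2 equiv), conc. H2SO4 (2 equiv), HC(OMe)3, 0 °C→rt
Reagents that add atoms: trimethyl orthoformate COC(OC)OC
Why: Hypervalent-iodine oxidative rearrangement of a flavanone (ring contraction by 1,2-aryl shift); iodine(III) adds to C3 of the enol ether anti to the C2 aryl, methanol re-forms the C4 ketal, and the ring-A carbon antiperiplanar to the equatorial C3–I bond migrates from C4 to C3 with inversion, which gives the 3-ester trans to the 2-aryl group while C2 is untouched.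

**Step 10**
Reactants: 17 methyl (2S,3S)-5-bromo-2-[3,5-dimethoxy-4-(pivaloyloxy)phenyl]-7-methoxy-2,3-dihydro-1-benzofuran-3-carboxylate
Product: 18 4-[(2S,3R)-5-bromo-3-(hydroxymethyl)-7-methoxy-2,3-dihydro-1-benzofuran-2-yl]-2,6-dimethoxyphenol
Conditions: LiAlH4 (3.5 equiv), THF, 0 °C, 1 h; Rochelle salt work-up
Reagents that add atoms: none
Why: LiAlH4 reduction of the methyl ester to the primary alcohol with concurrent reductive cleavage of the aryl pivalate; the aryl bromide survives at 0 °C and no stereocentre is touched (the descriptor at C3 changes from S to R only through CIP priorities).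

**Step 11**
Reactants: 18 4-[(2S,3R)-5-bromo-3-(hydroxymethyl)-7-methoxy-2,3-dihydro-1-benzofuran-2-yl]-2,6-dimethoxyphenol; 19 acrylic acid
Product: 20 (2E)-3-[(2S,3R)-2-(4-hydroxy-3,5-dimethoxyphenyl)-3-(hydroxymethyl)-7-methoxy-2,3-dihydro-1-benzofuran-5-yl]prop-2-enoic acid
Conditions: acrylic acid (2 equiv), Pd(OAc)2 (5 mol %), P(o-tol)3 (15 mol %), Et3N (4 equiv), DMF, 90 °C; 1 M HCl
Reagents that add atoms: none
Why: Mizoroki–Heck reaction; syn-insertion and syn-β-hydride elimination give the E-cinnamic acid, free phenol and alcohol are tolerated, and the stereocentres are not involved.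

**Compound list**
1 | 4-bromophenol | Oc1ccc(Br)cc1 | starting material
2 | acetyl chloride | CC(Cl)=O | starting material
3 | 4-bromophenyl acetate (not isolated) | CC(=O)Oc1ccc(Br)cc1 | intermediate
4 | 1-(5-bromo-2-hydroxyphenyl)ethan-1-one | CC(=O)c1cc(Br)ccc1O | intermediate
5 | 1-(5-bromo-2-hydroxy-3-iodophenyl)ethan-1-one | CC(=O)c1cc(Br)cc(I)c1O | intermediate
6 | 1-(5-bromo-2-hydroxy-3-methoxyphenyl)ethan-1-one | CC(=O)c1cc(Br)cc(OC)c1O | intermediate
7 | 4-methylphenol (p-cresol) | Cc1ccc(O)cc1 | starting material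
8 | 2,6-dibromo-4-methylphenol (not isolated) | Cc1cc(Br)c(O)c(Br)c1 | intermediate
9 | 2,6-dibromo-4-(dibromomethyl)phenol (not isolated) | Oc1c(Br)cc(C(Br)Br)cc1Br | intermediate
10 | 3,5-dibromo-4-hydroxybenzaldehyde | O=Cc1cc(Br)c(O)c(Br)c1 | intermediate
11 | 4-hydroxy-3,5-dimethoxybenzaldehyde (syringaldehyde) | COc1cc(C=O)cc(OC)c1O | intermediate
12 | 4-formyl-2,6-dimethoxyphenyl pivalate | COc1cc(C=O)cc(OC)c1OC(=O)C(C)(C)C | intermediate
13 | (2E)-1-(5-bromo-2-hydroxy-3-methoxyphenyl)-3-[3,5-dimethoxy-4-(pivaloyloxy)phenyl]prop-2-en-1-one | COc1cc(Br)cc(C(=O)/C=C/c2cc(OC)c(OC(=O)C(C)(C)C)c(OC)c2)c1O | intermediate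
14 | 4-[(2S)-6-bromo-8-methoxy-4-oxochroman-2-yl]-2,6-dimethoxyphenyl pivalate | O=C1C[C@@H](c2cc(OC)c(OC(=O)C(C)(C)C)c(OC)c2)Oc2c(OC)cc(Br)cc12 | intermediate
15 | 4-[(2S)-6-bromo-4,4,8-trimethoxychroman-2-yl]-2,6-dimethoxyphenyl pivalate (not isolated) | COC1(OC)C[C@@H](c2cc(OC)c(OC(=O)C(C)(C)C)c(OC)c2)Oc2c(OC)cc(Br)cc12 | intermediate
16 | 4-[(2S)-6-bromo-4,8-dimethoxy-2H-chromen-2-yl]-2,6-dimethoxyphenyl pivalate (not isolated) | COC1=C[C@@H](c2cc(OC)c(OC(=O)C(C)(C)C)c(OC)c2)Oc2c(OC)cc(Br)cc12 | intermediate
17 | methyl (2S,3S)-5-bromo-2-[3,5-dimethoxy-4-(pivaloyloxy)phenyl]-7-methoxy-2,3-dihydro-1-benzofuran-3-carboxylate (trans) | COc1cc([C@H]2Oc3c(OC)cc(Br)cc3[C@@H]2C(=O)OC)cc(OC)c1OC(=O)C(C)(C)C | intermediate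
18 | 4-[(2S,3R)-5-bromo-3-(hydroxymethyl)-7-methoxy-2,3-dihydro-1-benzofuran-2-yl]-2,6-dimethoxyphenol (trans) | COc1cc([C@H]2Oc3c(OC)cc(Br)cc3[C@@H]2CO)cc(OC)c1O | intermediate
19 | acrylic acid | C=CC(=O)O | starting material
20 | (2E)-3-[(2S,3R)-2-(4-hydroxy-3,5-dimethoxyphenyl)-3-(hydroxymethyl)-7-methoxy-2,3-dihydro-1-benzofuran-5-yl]prop-2-enoic acid | COc1cc([C@H]2Oc3c(OC)cc(/C=C/C(=O)O)cc3[C@@H]2CO)cc(OC)c1O | target

**Totals**
Total step count: 11. Longest linear sequence: 8 steps (1→2→3→7→8→9→10→11, or 4→5→6→7→8→9→10→11).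

**Three steps most likely to fail**

Step 8 (the proposed new step). The cyclisation may be slow or poorly selective, and the product can lose ee by retro-oxa-Michael reaction if left with the base. The fallback uses known chemistry and sets out from 13. Cyclisation with NaOAc in refluxing EtOH gives the racemic flavanone 4-(6-bromo-8-methoxy-4-oxochroman-2-yl)-2,6-dimethoxyphenyl pivalate F3. Preparative chiral SFC on a polysaccharide carbamate phase separates it into 14 and the (2R)-enantiomer 4-[(2R)-6-bromo-8-methoxy-4-oxochroman-2-yl]-2,6-dimethoxyphenyl pivalate F4. F4 is put back through the same NaOAc equilibration (ring opening to 13 and reclosure) to regenerate F3. The route is rejoined at 14.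

Step 9. With this substituted substrate the competing 2,3-shift of ring B (to an isoflavone) or dehydrogenation to the flavone may take over. The fallback replaces the oxidative rearrangement by a Wolff ring contraction and sets out from 14. Condensation with DMF dimethyl acetal (toluene, 90 °C) gives the enaminone 4-[(2R,3E)-6-bromo-3-[(dimethylamino)methylidene]-8-methoxy-4-oxochroman-2-yl]-2,6-dimethoxyphenyl pivalate F5. Base-free diazo transfer with TsN3 (MeCN, rt) gives the diazoketone 4-[(2R)-6-bromo-3-diazo-8-methoxy-4-oxochroman-2-yl]-2,6-dimethoxyphenyl pivalate F6. In F5 and F6 the descriptor at C2 is R only because of CIP priorities; the geometry is that of 14. Irradiation (365 nm) in MeOH gives the ring-contracted ketene, which is trapped as the methyl ester. Brief DBU treatment in toluene equilibrates C3 to the trans isomer, and the route is rejoined at 17.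

Step 3. Some exchange of the para bromide, hydrodeiodination or base-induced self-condensation of the ketone may lower the yield. The fallback avoids any halogen discrimination and sets out from 4. Duff formylation (hexamethylenetetramine, TFA, 90 °C, then aq. HCl) gives 3-acetyl-5-bromo-2-hydroxybenzaldehyde F1. Dakin oxidation (H2O2, aq. NaOH, 0 °C→rt) gives 1-(5-bromo-2,3-dihydroxyphenyl)ethan-1-one F2. Methylation with MeI (1.05 equiv) and Li2CO3 in DMF at 50 °C takes place at the 3-OH, because the 2-OH is chelated to the ketone, and the route is rejoined at 6.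

**Further compounds**
F1 | step 3 | 3-acetyl-5-bromo-2-hydroxybenzaldehyde | CC(=O)c1cc(Br)cc(C=O)c1O
F2 | step 3 | 1-(5-bromo-2,3-dihydroxyphenyl)ethan-1-one | CC(=O)c1cc(Br)cc(O)c1O
F3 | step 8 | 4-(6-bromo-8-methoxy-4-oxochroman-2-yl)-2,6-dimethoxyphenyl pivalate (racemic) | O=C1CC(c2cc(OC)c(OC(=O)C(C)(C)C)c(OC)c2)Oc2c(OC)cc(Br)cc12
F4 | step 8 | 4-[(2R)-6-bromo-8-methoxy-4-oxochroman-2-yl]-2,6-dimethoxyphenyl pivalate | O=C1C[C@H](c2cc(OC)c(OC(=O)C(C)(C)C)c(OC)c2)Oc2c(OC)cc(Br)cc12
F5 | step 9 | 4-[(2R,3E)-6-bromo-3-[(dimethylamino)methylidene]-8-methoxy-4-oxochroman-2-yl]-2,6-dimethoxyphenyl pivalate | CN(C)/C=C1/C(=O)c2cc(Br)cc(OC)c2O[C@@H]1c3cc(OC)c(OC(=O)C(C)(C)C)c(OC)c3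
F6 | step 9 | 4-[(2R)-6-bromo-3-diazo-8-methoxy-4-oxochroman-2-yl]-2,6-dimethoxyphenyl pivalate | [N-]=[N+]=C1C(=O)c2cc(Br)cc(OC)c2O[C@@H]1c3cc(OC)c(OC(=O)C(C)(C)C)c(OC)c3
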